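**Retrosynthetic overview**
1. Target 16 ⇐ C14 allylic alcohol 15 ⇐ 10-methyl macrocycle 14, by late SeO2 oxidation of C14 that also turns the C1=C10 ring olefin from ring-trans to ring-cis.
2. 14 ⇐ 8α-alcohol 12, by Mitsunobu inversion at C8 with isovaleric acid.
3. Key step: 12 ⇐ acyclic epoxy dialdehyde 7 + C4 linchpin 10, a [9+1] double chromium allylation with lactonisation that forms C6–C7, C7–C8 and O–C12, closing the γ-lactone and the ten-membered carbocycle together and setting C6, C7 and C8.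
4. 7 ⇐ epoxy diol 6 ⇐ dienediol 5 (Sharpless epoxidation sets C4/C5) ⇐ neryl acetate 1 (SeO2, Wittig, hydroboration).
5. Ring order: epoxide (step 4), then γ-lactone and ten-membered ring in one operation (step 7).

Assumption: germacrane numbering (C1–C15) is used; "ring-trans" means C9 anti to C2 across C1=C10 (compounds 12, 14) and "ring-cis" means C9 syn to C2 (15, 16), although all four are E by CIP. The route is a proposal and has not been run; the key step is a new method.

**Step 1**
Reactants: 1 neryl acetate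
Product: 2 (2E,6Z)-8-acetoxy-2,6-dimethylocta-2,6-dienal
Conditions: SeO2 (1.2 eq), 1,4-dioxane, 80 °C, 4 h
Reagents that add atoms: selenium dioxide, O=[Se]=O
Why: Riley allylic oxidation (ene reaction, then [2,3]-sigmatropic shift) attacks the E-methyl of the electron-rich terminal olefin and with stoichiometric SeO2 at 80 °C runs on to the (E)-enal, while the 2,3-olefin is deactivated by the allylic acetate.

**Step 2**
Reactants: 2 (2E,6Z)-8-acetoxy-2,6-dimethylocta-2,6-dienal
Product: 3 (2Z,6E)-3,7-dimethylnona-2,6,8-trien-1-yl acetate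
Conditions: Ph3PCH3Br (1.1 eq), n-BuLi (1.05 eq), THF, 0 °C; then 2, −78 → 0 °C
Reagents that add atoms: methyltriphenylphosphonium bromide, C[P+](c1ccccc1)(c1ccccc1)c1ccccc1.[Br-]
Why: Wittig methylenation; at −78 °C the enal reacts far faster than the acetate and the E-trisubstituted olefin is untouched.

**Step 3**
Reactants: 3 (2Z,6E)-3,7-dimethylnona-2,6,8-trien-1-yl acetate
Product: 5 (2Z,6E)-3,7-dimethylnona-2,6-diene-1,9-diol, via B-alkyl-9-BBN adduct 4 (not isolated)
Conditions: 9-BBN (1.1 eq), THF, 0 °C → rt; then 3 M NaOH, 30% H2O2, 0 → 50 °C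
Reagents that add atoms: 9-BBN, B1C2CCCC1CCC2 (boryl group of 4); hydrogen peroxide, OO (oxygen of the new C8–OH in 5)
Why: 9-BBN hydroboration is selective for the monosubstituted terminus of the diene (boron on C8), and alkaline peroxide oxidation with concurrent acetate saponification gives the diol; no stereocentre is formed.

**Step 4**
Reactants: 5 (2Z,6E)-3,7-dimethylnona-2,6-diene-1,9-diol
Product: 6 [(2S,3R)-3-[(3E)-6-hydroxy-4-methylhex-3-en-1-yl]-3-methyloxiran-2-yl]methanol
Conditions: Ti(OiPr)4 (10 mol%), L-(+)-diethyl tartrate (12 mol%), t-BuOOH (1.5 eq, decane), 4 Å MS, CH2Cl2, −20 °C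
Reagents that add atoms: tert-butyl hydroperoxide, CC(C)(C)OO
Why: Katsuki–Sharpless asymmetric epoxidation touches only the allylic-alcohol olefin, and L-(+)-tartrate on the (Z)-allylic alcohol gives the (2S,3R)-epoxy alcohol (about 90% ee expected by analogy with nerol), fixing C4 (R) and C5 (S) as the cis-epoxide.

**Step 5**
Reactants: 6 [(2S,3R)-3-[(3E)-6-hydroxy-4-methylhex-3-en-1-yl]-3-methyloxiran-2-yl]methanol
Product: 7 (2R,3R)-3-methyl-3-[(3E)-4-methyl-6-oxohex-3-en-1-yl]oxirane-2-carbaldehyde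
Conditions: Dess–Martin periodinane (2.5 eq), NaHCO3, CH2Cl2, 0 °C → rt; used crude
Reagents that add atoms: none
Why: Dess–Martin oxidation of both primary alcohols under buffered, non-basic conditions avoids conjugation of the β,γ-unsaturated aldehyde and epimerisation of the epoxy aldehyde (the 2R descriptor is a CIP change only).

**Step 6**
Reactants: 8 methyl 2-(bromomethyl)acrylate
Product: 10 methyl (Z)-3-bromo-2-(bromomethyl)prop-2-enoate, via tribromo ester 9 (not isolated)
Conditions: Br2 (1.0 eq), CH2Cl2, 0 °C → rt; then i-Pr2NEt (1.05 eq), 0 °C → rt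
Reagents that add atoms: bromine, BrBr
Why: bromine addition to the acrylate followed by E2 loss of HBr from the tribromide (no α-H, so only the vinyl bromide can form) gives the 1,3-dibromide; its E/Z geometry is irrelevant because both isomers give the same allylchromium.

**Step 7 (key step)**
Reactants: 7 (2R,3R)-3-methyl-3-[(3E)-4-methyl-6-oxohex-3-en-1-yl]oxirane-2-carbaldehyde; 10 methyl (Z)-3-bromo-2-(bromomethyl)prop-2-enoate
Product: 12 (4R,5S,6S,7R,8S)-4,5-epoxy-8-hydroxygermacra-1(10),11(13)-dien-12,6-olide (ring-trans 1(10)-olefin, 8α-OH), via bromolactone aldehyde 11 (not isolated)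
Conditions: CrCl2 (8 eq, Ni-free), THF, rt; 7 + 10 (1.05 eq) added by syringe pump over 10 h (final 3 mM); aq NH4Cl
Reagents that add atoms: methyl (Z)-3-bromo-2-(bromomethyl)prop-2-enoate (10), COC(=O)/C(CBr)=C/Br
Why: Proposed new method: a one-pot [9+1] double Nozaki–Hiyama–Kishi-type allylation in which 10 serves as a C7 1,1-dianion equivalent — Cr(II) reduces the allylic C–Br of 10 to a γ-bromoallylchromium that adds through its bromine-bearing carbon to the more electrophilic α,β-epoxy aldehyde of 7 (Felkin–Anh, anti to the epoxide C–O, sets 6S), the chromium alkoxide lactonises onto the neighbouring ester (gives 11), Cr(II) then reduces the secondary allylic C7–Br to a butenolide-type allylchromium (C7 stereocentre erased) that closes the ten-membered ring on the C8 aldehyde through C7, anti to the C6 substituent (trans-lactone, 7R), via a chair Zimmerman–Traxler transition state with C9 equatorial (8S); the closest known reactions are γ-haloallylchromium additions to aldehydes (Takai–Utimoto type), the CrCl2 route from 2-(bromomethyl)acrylates to α-methylene-γ-butyrolactones, Cr/Zn allylations with 3-(bromomethyl)butenolides, and intramolecular NHK allylation to close germacranolide rings.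

**Step 8**
Reactants: 12 (4R,5S,6S,7R,8S)-4,5-epoxy-8-hydroxygermacra-1(10),11(13)-dien-12,6-olide; 13 isovaleric acid
Product: 14 (4R,5S,6S,7R,8R)-4,5-epoxy-8-(3-methylbutanoyloxy)germacra-1(10),11(13)-dien-12,6-olide (ring-trans 1(10)-olefin)
Conditions: PPh3 (2 eq), DIAD (2 eq), toluene, 0 °C (betaine pre-formed); then 13 (2 eq), then 12, 0 °C → rt
Reagents that add atoms: isovaleric acid (13), CC(C)CC(=O)O
Why: Mitsunobu esterification: SN2 displacement of the C8 alkoxyphosphonium by isovalerate inverts C8 (S → R) and gives the 8β-ester; the C8 configuration of 12 must be confirmed by J(7,8)/NOE before this step.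

**Step 9**
Reactants: 14 (4R,5S,6S,7R,8R)-4,5-epoxy-8-(3-methylbutanoyloxy)germacra-1(10),11(13)-dien-12,6-olide
Product: 15 (4R,5S,6S,7R,8R)-4,5-epoxy-14-hydroxy-8-(3-methylbutanoyloxy)germacra-1(10),11(13)-dien-12,6-olide (ring-cis 1(10)-olefin)
Conditions: SeO2 (0.5 eq), t-BuOOH (2 eq), CH2Cl2, rt, 24–48 h
Reagents that add atoms: selenium dioxide, O=[Se]=O (oxygen carrier); tert-butyl hydroperoxide, CC(C)(C)OO (terminal oxidant)
Why: SeO2/t-BuOOH allylic oxidation: ene attack at C1 with H-abstraction from the C14 methyl (C9 is deactivated by the adjacent acyloxy group), then a [2,3]-shift returns the olefin to C1=C10 with CH2OH anti to C2, so the ring olefin changes from trans to cis, as known for parthenolide-type 10-methyl-germacra-1(10)-en-olides.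

**Step 10**
Reactants: 15 (4R,5S,6S,7R,8R)-4,5-epoxy-14-hydroxy-8-(3-methylbutanoyloxy)germacra-1(10),11(13)-dien-12,6-olide
Product: 16 CNP0260081.1, (4R,5S,6S,7R,8R)-4,5-epoxy-8-(3-methylbutanoyloxy)-14-oxogermacra-1(10),11(13)-dien-12,6-olide (ring-cis 1(10)-olefin)
Conditions: Dess–Martin periodinane (1.3 eq), NaHCO3, CH2Cl2, 0 °C → rt
Reagents that add atoms: none
Why: Dess–Martin oxidation of the allylic alcohol to the enal under neutral conditions leaves olefin geometry, epoxide, lactone and ester untouched.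

**Compound list**
1 | neryl acetate | CC(C)=CCC/C(C)=C\COC(C)=O | starting material
2 | (2E,6Z)-8-acetoxy-2,6-dimethylocta-2,6-dienal | O=C/C(C)=C/CC/C(C)=C\COC(C)=O | intermediate
3 | (2Z,6E)-3,7-dimethylnona-2,6,8-trien-1-yl acetate | C=C/C(C)=C/CC/C(C)=C\COC(C)=O | intermediate
4 | 9-[(3E,7Z)-9-acetoxy-3,7-dimethylnona-3,7-dien-1-yl]-9-borabicyclo[3.3.1]nonane | CC(=O)OC/C=C(C)\CC/C=C(C)/CCB1C2CCCC1CCC2 | intermediate
5 | (2Z,6E)-3,7-dimethylnona-2,6-diene-1,9-diol | OCC/C(C)=C/CC/C(C)=C\CO | intermediate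
6 | [(2S,3R)-3-[(3E)-6-hydroxy-4-methylhex-3-en-1-yl]-3-methyloxiran-2-yl]methanol | OCC/C(C)=C/CC[C@@]1(C)O[C@H]1CO | intermediate
7 | (2R,3R)-3-methyl-3-[(3E)-4-methyl-6-oxohex-3-en-1-yl]oxirane-2-carbaldehyde | O=CC/C(C)=C/CC[C@@]1(C)O[C@H]1C=O | intermediate
8 | methyl 2-(bromomethyl)acrylate | C=C(CBr)C(=O)OC | starting material
9 | methyl 2,3-dibromo-2-(bromomethyl)propanoate | COC(=O)C(Br)(CBr)CBr | intermediate
10 | methyl (Z)-3-bromo-2-(bromomethyl)prop-2-enoate | COC(=O)/C(CBr)=C/Br | intermediate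
11 | (5R)-4-bromo-3-methylidene-5-[(2S,3R)-3-methyl-3-[(3E)-4-methyl-6-oxohex-3-en-1-yl]oxiran-2-yl]oxolan-2-one (C4–Br epimers, inconsequential) | C=C1C(=O)O[C@H]([C@@H]2O[C@]2(C)CC/C=C(C)/CC=O)C1Br | intermediate
12 | (4R,5S,6S,7R,8S)-4,5-epoxy-8-hydroxygermacra-1(10),11(13)-dien-12,6-olide, ring-trans olefin | C=C1C(=O)O[C@H]2[C@H]1[C@@H](O)C/C(C)=C/CC[C@@]1(C)O[C@@H]21 | intermediate
13 | isovaleric acid (3-methylbutanoic acid) | CC(C)CC(=O)O | starting material
14 | (4R,5S,6S,7R,8R)-4,5-epoxy-8-(3-methylbutanoyloxy)germacra-1(10),11(13)-dien-12,6-olide, ring-trans olefin | C=C1C(=O)O[C@H]2[C@H]1[C@H](OC(=O)CC(C)C)C/C(C)=C/CC[C@@]1(C)O[C@@H]21 | intermediate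
15 | (4R,5S,6S,7R,8R)-4,5-epoxy-14-hydroxy-8-(3-methylbutanoyloxy)germacra-1(10),11(13)-dien-12,6-olide, ring-cis olefin | C=C1C(=O)O[C@H]2[C@H]1[C@H](OC(=O)CC(C)C)C/C(CO)=C\CC[C@@]1(C)O[C@@H]21 | intermediate
16 | CNP0260081.1, (4R,5S,6S,7R,8R)-4,5-epoxy-8-(3-methylbutanoyloxy)-14-oxogermacra-1(10),11(13)-dien-12,6-olide, ring-cis olefin | C=C1C(=O)O[C@H]2[C@H]1[C@H](OC(=O)CC(C)C)C/C(C=O)=C\CC[C@@]1(C)O[C@@H]21 | target

**Step count**
Total steps: 10. Longest linear sequence: 9 (steps 1–5 and 7–10); step 6 is a one-step side branch.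

**Three steps most likely to fail**

Step 7 (key cascade). The risks are attack of the first allylchromium at the C8 aldehyde instead of C6 (which would lead to the 8,12-lactone), double intermolecular addition, 1,4-elimination of the allylchromium, and the C8 facial outcome. The fallback separates the two C–C bond formations by masking the C8 terminus. It sets out from 3 and returns at 11, which is then cyclised alone to 12 with CrCl2 at high dilution. Hydroboration of 3 with 9-BBN and a neutral NaBO3 work-up keeps the acetate and gives (2Z,6E)-9-hydroxy-3,7-dimethylnona-2,6-dien-1-yl acetate F1. TBSCl/imidazole gives the silyl ether acetate F2, and K2CO3/MeOH gives the allylic alcohol F3. Sharpless epoxidation with L-(+)-diethyl tartrate gives the (2S,3R)-epoxy alcohol F4, and Dess–Martin oxidation gives the (2R,3R)-epoxy aldehyde F5. A zinc Barbier reaction of F5 with 10 in THF/aq NH4Cl, with lactonisation, gives the silyl-protected bromolactone F6. HF·pyridine gives the bromolactone alcohol F7, and Dess–Martin oxidation gives 11.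

Step 8 (Mitsunobu inversion). The alcohol is hindered and homoallylic, so elimination or phosphine addition to the methylene lactone may compete. The fallback sets out from 12 and returns at 14: MsCl/Et3N gives the 8α-methanesulfonate F8, and SN2 displacement with cesium isovalerate (18-crown-6, DMF, 50 °C) gives 14 with the same inversion.

Step 9 (late allylic oxidation with olefin isomerisation). Regiochemistry (C14 against C9) and the trans-to-cis switch rest on analogy with a diastereomeric epoxide series. The fallback replaces the selenium [2,3] manifold by an ionic ene-chlorination and SN2′ oxidation. It sets out from 14 and returns at 16, bypassing 15. Ca(OCl)2/CO2 in CH2Cl2/H2O (HOCl ene-type chlorination of the only electron-rich olefin) gives the 1-chloro-10(14)-ene isovalerate F9. Trimethylamine N-oxide in MeCN/DMSO (SN2′ Ganem oxidation at the exocyclic CH2) gives the thermodynamically preferred (E)-enal 16.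

**Further compounds**
F1 | step 7 | (2Z,6E)-9-hydroxy-3,7-dimethylnona-2,6-dien-1-yl acetate | OCC/C(C)=C/CC/C(C)=C\COC(C)=O
F2 | step 7 | (2Z,6E)-9-(tert-butyldimethylsilyloxy)-3,7-dimethylnona-2,6-dien-1-yl acetate | CC(C)(C)[Si](C)(C)OCC/C(C)=C/CC/C(C)=C\COC(C)=O
F3 | step 7 | (2Z,6E)-9-(tert-butyldimethylsilyloxy)-3,7-dimethylnona-2,6-dien-1-ol | CC(C)(C)[Si](C)(C)OCC/C(C)=C/CC/C(C)=C\CO
F4 | step 7 | [(2S,3R)-3-[(3E)-6-(tert-butyldimethylsilyloxy)-4-methylhex-3-en-1-yl]-3-methyloxiran-2-yl]methanol | CC(C)(C)[Si](C)(C)OCC/C(C)=C/CC[C@@]1(C)O[C@H]1CO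
F5 | step 7 | (2R,3R)-3-[(3E)-6-(tert-butyldimethylsilyloxy)-4-methylhex-3-en-1-yl]-3-methyloxirane-2-carbaldehyde | CC(C)(C)[Si](C)(C)OCC/C(C)=C/CC[C@@]1(C)O[C@H]1C=O
F6 | step 7 | (5R)-4-bromo-5-[(2S,3R)-3-[(3E)-6-(tert-butyldimethylsilyloxy)-4-methylhex-3-en-1-yl]-3-methyloxiran-2-yl]-3-methylideneoxolan-2-one | C=C1C(=O)O[C@H]([C@@H]2O[C@]2(C)CC/C=C(C)/CCO[Si](C)(C)C(C)(C)C)C1Br
F7 | step 7 | (5R)-4-bromo-5-[(2S,3R)-3-[(3E)-6-hydroxy-4-methylhex-3-en-1-yl]-3-methyloxiran-2-yl]-3-methylideneoxolan-2-one | C=C1C(=O)O[C@H]([C@@H]2O[C@]2(C)CC/C=C(C)/CCO)C1Br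
F8 | step 8 | (4R,5S,6S,7S,8S)-4,5-epoxy-8-(methanesulfonyloxy)germacra-1(10),11(13)-dien-12,6-olide, ring-trans olefin | C=C1C(=O)O[C@H]2[C@H]1[C@@H](OS(C)(=O)=O)C/C(C)=C/CC[C@@]1(C)O[C@@H]21
F9 | step 9 | (4R,5S,6S,7R,8R)-1-chloro-4,5-epoxy-8-(3-methylbutanoyloxy)germacra-10(14),11(13)-dien-12,6-olide (C1 epimers) | C=C1C(=O)O[C@H]2[C@H]1[C@H](OC(=O)CC(C)C)CC(=C)C(Cl)CC[C@@]1(C)O[C@@H]21
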